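Remark on the chemistry: (R)-2-methylbutanoic acid is assumed to be purchased as the single enantiomer, so the configuration of the target comes from the chiral pool. Ring B is numbered as a chromanone (O1, C2–C4, C4a, C5–C8, C8a) and ring A as C1′–C6′ with the acyl group on C1′.

## Structural features

The target is a diarylmethane. Ring A is a fully substituted acylphloroglucinol monomethyl ether (C1′ acyl, C2′–OH, C3′–CH3, C4′–OCH3, C6′–OH) joined through C5′ and one CH2 group to C8 of ring B, the benzene ring of a 5,7-dihydroxy-2,2,6-trimethylchroman-4-one. Ring B is fused through C4a–C8a to the 2,2-dimethyldihydropyranone, with O1 on C8a and the carbonyl C4 on C4a, so the C6 methyl lies between C5–OH and C7–OH, and C8 lies between C7–OH and O1. The only stereocentre is C2 of the (R)-2-methylbutanoyl chain; it has no stereogenic neighbour, but it is α to an aryl ketone and can be lost by enolisation or through a ketene during acylation. Fragile points are the electron-rich phenols (oxidation), the diarylmethane link (retro-Friedel–Crafts scrambling in hot acid or base) and the O1–C2 bond (retro-oxa-Michael opening in strong base). The real difficulties are regiochemical: placing the ring B methyl at C6 and not at C8, since acid condensation of a methylphloroglucinol with a senecioyl unit can close through either flanking hydroxyl, and joining two different phenols through one carbon without forming symmetrical dimers. The key step uses the fact that the array O1–C8a=C4a–C4(=O) of ring B already exists as O1–C6=C5–C4(=O) in a 2,2-dimethyl-2,3-dihydropyran-4-one: if C5, C6, C7 and C8 are built onto that double bond, the ring fusion cannot come out the other way round.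

## Logic of the disconnections

**22 to 14 and 20 (through 21).** The bond C8–CH2 is cut and the bridge carbon stays on ring A as an aminomethyl group. Both 14 and 21 have a single reactive ring carbon, so only the crossed diarylmethane can form by direct substitution; a one-carbon linker added to two free phenols would give all three dimers. The cut halves the molecule and confines the stereocentre to one half. The forward step must release 21 under neutral conditions and at moderate temperature, because the product can scramble by retro-Friedel–Crafts exchange and the α-stereocentre can enolise.

**20 to 19.** The bond C5′–CH2 is cut (aminomethylation in the forward sense). C5′ is the only free position of 19, so no regiochemical question arises, and 20 is a stable, isolable latent quinone methide. The forward step must stop at the amine and not run on to the symmetrical diarylmethane, which calls for an excess of a preformed one-carbon iminium donor.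

**19 to 18.** The O–CH3 bond at C4′ is cut. The hydroxyl para to the acyl group is more acidic than the two ortho hydroxyls and is not held in a hydrogen bond, so the methyl group can be put on last without protecting groups. The forward step needs exactly one equivalent of base and of methylating agent.

**18 to 16 and 15 (through 17).** The bond C1′–C(=O) is cut. The two free positions of 16 are equivalent, so monoacylation gives one product, and the stereocentre is bought with 15. The forward step must not let the acylium ion derived from 17 lose its α-proton.

**14 to 13.** The O–Si bond at C7 is cut. The silyl group is needed only because it makes the alkyne partner of the key step polarised and stable; fluoride removes it without touching the rest.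

**13 to 5 and 8 (through 9, 10, 11 and 12).** Four bonds of ring B are cut: C8–C8a, C5–C6, C7–C8 and C4a–C5. The benzene ring is thereby assembled on the C=C of a pyranone that already carries O1, C2 with both methyl groups, C3 and C4, so six substituent positions are fixed in one operation. Position by position, the carbonyl carbon of the diazo ketone becomes C5 (phenol), the diazo carbon becomes C8 (CH), the methyl-bearing alkyne carbon becomes C6 and the silyloxy-bearing one C7; 13 therefore has the required constitution and not that of the 8-methyl isomer, and the structures of 5, 8 and 13 need no correction. The C4 ketone of 5 is left free: as part of a vinylogous ester it is inert to ketenes and ynol ethers, and in 13 it holds the C5 hydroxyl in a hydrogen bond. Three refinements over a plain ultraviolet photolysis are built in: light near 440 nm, where only the diazo ketone absorbs; a dark thermal stage separated from the photochemical one; and the triisopropylsilyl group, which enforces O-silylation of 7, resists 1,3-shift on heating and is fluoride-labile. The forward step demands a clean Wolff rearrangement and capture of 9 by 8 faster than ketene dimerisation.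

**5 to 2 and 3 (through 4).** The C–C bond between the acyl carbon and the diazo carbon is cut. Compound 3 is used as the non-explosive stand-in for the parent diazoalkane; it is still highly toxic by inhalation and is handled in closed equipment. Acylation of 3 must be faster than its dipolar addition to the C=C of 4.

**2 to 1.** The ester C–O bond is cut. Compound 1 is a bulk chemical that contains the whole O1–C(=C)–C(=O) array, the gem-dimethyl group and a carboxyl carbon on exactly the carbon that must migrate. The forward step must free the acid without leaving the pyran ring open.

**8 to 6 (through 7).** The O–Si bond is cut, and 7 is traced to the carbonyl group of 6 plus one carbon from a dihalomethane, with a 1,2-shift of the methyl group. This gives a three-carbon ynol ether from a two-carbon ester in one flask. Addition to the carbonyl group of 6 must outrun its enolisation, and silylation of 7 must occur on oxygen.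

## Other disconnections considered

**Alternative 1:** The cut is in ring A, at C1′–C(=O) and C6′–O together.
- Forward step: fluoride would release an aryne between C1′ and C6′ from 3,5-dimethoxy-4-methyl-2-(trimethylsilyl)phenyl trifluoromethanesulfonate (A2). The carboxylate of 15 would add to the aryne carbon remote from the methoxy group, the aryl anion would attack the acyl carbon, and the four-membered intermediate would open to (R)-1-(6-hydroxy-2,4-dimethoxy-3-methylphenyl)-2-methylbutan-1-one (A1). No ring closes.
- In its favour: the acyl group arrives without an acylium ion, so the ketene path to racemisation is closed. The three oxygens of ring A come out differentiated in A1; chelation-directed cleavage of the C2′ methyl ether next to the carbonyl would lead to 19 without relying on the relative acidity of three phenols. On oxygen differentiation this alternative is the better of the two.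
- Against it here: A2 is not an article of commerce and needs several steps from a phenol that must itself be made. The insertion runs with fluoride at elevated temperature, which is basic enough to threaten the α-stereocentre of A1 after all. Simple O-arylation to an aryl ester competes with acyl transfer.
- Comparison: this cut addresses ring A and the stereocentre, not the ring B regiochemistry that the chosen key step solves, so it competes with steps 6 and 7 and not with step 4. Against those two steps it is longer (at least five operations) and at best equal on stereochemical safety.

**Alternative 2:** Ring B is cut at C4a–C5 and C8–C8a; the pyranone C=C is again kept as C4a–C8a, but C5–C8 come as one four-carbon piece.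
- Forward step: 1-methoxy-2-methyl-1,3-bis[(trimethylsilyl)oxy]buta-1,3-diene (A5) would add to 2,2-dimethyl-5-(phenylsulfinyl)-2,3-dihydro-4H-pyran-4-one (A4). The unsubstituted terminus of A5 would bond to the oxygen-bearing carbon of A4 (C8–C8a) and the ketene-acetal terminus to the sulfinyl-bearing carbon (C4a–C5). Loss of the sulfur group as a sulfenic acid, of the methoxy group and of both silyl groups would aromatise the adduct to 5,7-dihydroxy-2,2,6-trimethylchroman-4-one (A3), which has the constitution of 14.
- In its favour: no diazo compound and no light. A3 would be reached with both phenols free, so the desilylation of step 5 is saved. The diene carries the C6 methyl between its two oxygens, so that pattern is as secure as in the chosen plan. On operational safety and ease of scale-up this alternative is the better one.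
- Against it here: the C=C of a dihydropyranone is donor-substituted and a weak dienophile, so the sulfinyl group must do all the activating. The addition would more likely be a stepwise Mukaiyama–Michael/Claisen sequence, and the enolate formed after the first bond could expel O1 (retro-oxa-Michael), opening the pyran ring on which the plan depends. A4 and A5 each need two or three steps, and A5 is moisture-sensitive.
- Comparison: on structure both plans lock the fusion direction with a preformed pyranone. On mechanism the chosen plan fixes the orientation through connectivity (O1 sits on the migrating carbon), whereas here it rests on polarity matching of two unsymmetrical partners. On step economy the two are about equal, roughly five operations to the dihydroxychromanone either way.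

**Alternative 3:** The pyranone ring, not the benzene ring, is disconnected: C8a–O1, C4a–C4 and O1–C2 are cut.
- Forward step: the aryne from A2 would be released between C4a and C8a. The carboxylate oxygen of 3-methylbut-2-enoic acid (A7) would bond to C8a, remote from the methoxy group; acyl transfer to C4a would give an ortho-hydroxyaryl enone, and oxa-Michael addition of the phenoxide would close the ring to 5,7-dimethoxy-2,2,6-trimethylchroman-4-one (A6).
- In its favour: insertion followed by oxa-Michael closure with exactly this acid is an established way to 2,2-dimethylchromanones, so the key step has a closer precedent than the chosen one; on this point the alternative is the better. The acid partner A7 is a cheap bulk chemical. One aryne precursor, A2, would serve both rings if combined with alternative 1. The methoxy group beside the aryne dictates the orientation.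
- Against it here: A2 takes several steps. More seriously, A6 carries two methyl ethers, and the one at C7 has no neighbouring carbonyl to direct its cleavage. The strong Lewis acids needed for it also attack the tertiary alkyl aryl ether O1–C2, and ring opening with re-closure through the other oxygen would scramble the 6-methyl/8-methyl orientation that the step was meant to secure.
- Comparison: on structure both plans define the ring fusion. On mechanism this one is purely ionic and thermal where the chosen one is photochemical. On step economy it is longer (precursor synthesis, insertion, double demethylation), and the chosen plan ends in a fluoride-labile silyl ether instead of two methyl ethers.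

Key step: step 4

## Route

Step 1
Reactants: 1 butopyronoxyl (butyl 2,2-dimethyl-4-oxo-3,4-dihydro-2H-pyran-6-carboxylate)
Product: 2 2,2-dimethyl-4-oxo-3,4-dihydro-2H-pyran-6-carboxylic acid
Conditions: LiOH·H2O (1.1 equiv), THF/H2O, 0 °C; then 1 M HCl to pH 2
Reagents that add atoms: lithium hydroxide, [Li+].[OH-]
Why: Saponification of the activated α-alkoxyacrylate ester should be fast at 0 °C; if the basic medium opens the ring by retro-oxa-Michael elimination across O1–C2, acidification should close it again, since the cyclic form is the favoured one.

Step 2
Reactants: 2 2,2-dimethyl-4-oxo-3,4-dihydro-2H-pyran-6-carboxylic acid; 3 (trimethylsilyl)diazomethane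
Product: 5 6-(2-diazoacetyl)-2,2-dimethyl-2,3-dihydro-4H-pyran-4-one, via acid chloride 4 (not isolated)
Conditions: (COCl)2 (1.1 equiv), DMF (cat.), CH2Cl2, 0 °C to rt; evaporate; then 3 (2.0 equiv, hexane solution), MeCN/THF, 0 °C, dark
Reagents that add atoms: none
Why: Vilsmeier-type activation gives 4 (its chlorine comes from (COCl)2 and leaves again as Me3SiCl); C-acylation of 3 followed by chloride-induced desilylation then gives the diazo ketone (Arndt–Eistert-type acylation of a diazoalkane). The alkoxy group on the C=C of 4 lowers its reactivity as a dipolarophile, so acylation should be faster than pyrazoline formation at 0 °C.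

Step 3
Reactants: 6 ethyl acetate
Product: 8 triisopropyl(prop-1-yn-1-yloxy)silane, via lithium ynolate 7 (not isolated)
Conditions: CH2Br2, lithium 2,2,6,6-tetramethylpiperidide (LiTMP, 2.2 equiv), THF, −78 °C; then n-BuLi, −78 to 0 °C; then i-Pr3SiCl, −78 °C to rt
Reagents that add atoms: dibromomethane, BrCBr; chlorotriisopropylsilane, CC(C)[Si](Cl)(C(C)C)C(C)C
Why: Kowalski ester homologation: LiCHBr2 adds to the ester carbonyl, loss of ethoxide and deprotonation give a dibromo enolate, and bromine–lithium exchange with 1,2-shift of the methyl group (carbenoid rearrangement) gives ynolate 7. The bulky silyl chloride should silylate 7 on oxygen and not on carbon.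

Step 4
Reactants: 5 6-(2-diazoacetyl)-2,2-dimethyl-2,3-dihydro-4H-pyran-4-one; 8 triisopropyl(prop-1-yn-1-yloxy)silane
Product: 13 5-hydroxy-2,2,6-trimethyl-7-[(triisopropylsilyl)oxy]chroman-4-one, via vinylketene 9 (not isolated), via vinylcyclobutenone 10 (not isolated), via dienylketene 11 (not isolated), via cyclohexadienone 12 (not isolated)
Conditions: 8 (1.5 equiv), hν (LEDs, λmax about 440 nm), degassed toluene (0.02 M), 20 °C; then 80 °C, dark
Reagents that add atoms: none
Why: Excitation of the diazo ketone chromophore of 5 expels N2 and the pyranonyl group migrates to the carbene carbon (Wolff rearrangement, new bond C8–C8a), giving vinylketene 9, whose alkene is the pyranone C=C (future C4a=C8a). Ketene 9 and ynol ether 8 combine without further light in a [2+2] cycloaddition (C5–C6 and C7–C8) to cyclobutenone 10. On warming, 10 opens by 4π-electrocyclic cleavage of C5–C8 to dienylketene 11, and ring B is closed by thermal, disrotatory 6π-electrocyclisation (C4a–C5) to 12, which enolises to the phenol 13. The closest known reaction type is the Danheiser benzannulation in its photo-Wolff form with siloxyalkynes, which gives resorcinol monosilyl ethers; what is new is only that the vinyl unit is the C=C of a vinylogous ester. No stereocentre is formed, since the sp3 carbons of 10 and 12 become aromatic. Regiochemistry needs the methyl-bearing carbon of 8 to bond to the ketene carbonyl carbon, which the oxygen-induced polarisation of the ynol ether secures, so CH3 ends on C6 beside the C5 hydroxyl and the silyloxy group on C7; the direction of ring fusion needs no control because O1 is already on the migrating carbon. Chemoselectivity of excitation is secured by the wavelength: near 440 nm only the diazo ketone should absorb, the enones of 10 and 13 are transparent, and enone–alkyne photocycloaddition should not compete. The 6π-closure is polarity-matched (the enol-ether β-carbon C4a attacks the ketene carbon), and the C5 hydroxyl of 13 is held by the C4 carbonyl, which should protect it from acylation by 9.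

Step 5
Reactants: 13 5-hydroxy-2,2,6-trimethyl-7-[(triisopropylsilyl)oxy]chroman-4-one
Product: 14 5,7-dihydroxy-2,2,6-trimethylchroman-4-one
Conditions: Bu4NF (1.1 equiv), AcOH (1.1 equiv), THF, 0 °C
Reagents that add atoms: none
Why: Fluoride cleaves the aryl silyl ether at silicon; buffering with acetic acid keeps the medium from opening the chromanone by retro-oxa-Michael reaction.

Step 6
Reactants: 15 (R)-2-methylbutanoic acid; 16 2-methylbenzene-1,3,5-triol (2-methylphloroglucinol)
Product: 18 (R)-2-methyl-1-(2,4,6-trihydroxy-3-methylphenyl)butan-1-one, via acid chloride 17 (not isolated)
Conditions: (COCl)2, DMF (cat.), CH2Cl2, 0 °C to rt; then 16 (1.0 equiv), AlCl3 (3.5 equiv), CH2Cl2/MeNO2, 0 °C to rt; aq. HCl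
Reagents that add atoms: none
Why: Friedel–Crafts C-acylation of a phloroglucinol: the two free ring positions of 16 are equivalent, and the first acyl group deactivates the ring against a second. The stereocentre comes unchanged from 15, provided the low temperature keeps the acylium ion from losing its α-proton.

Step 7
Reactants: 18 (R)-2-methyl-1-(2,4,6-trihydroxy-3-methylphenyl)butan-1-one
Product: 19 (R)-1-(2,6-dihydroxy-4-methoxy-3-methylphenyl)-2-methylbutan-1-one
Conditions: Me2SO4 (1.0 equiv), K2CO3 (1.0 equiv), acetone, rt
Reagents that add atoms: dimethyl sulfate, COS(=O)(=O)OC
Why: Williamson O-methylation with one equivalent of base: the C4′ hydroxyl para to the acyl group is the most acidic and is not hydrogen-bonded, so its phenoxide should form and react first. The hindered, chelated ketone should not enolise under these conditions, so the stereocentre is kept.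

Step 8
Reactants: 19 (R)-1-(2,6-dihydroxy-4-methoxy-3-methylphenyl)-2-methylbutan-1-one
Product: 20 (R)-1-{3-[(dimethylamino)methyl]-2,6-dihydroxy-4-methoxy-5-methylphenyl}-2-methylbutan-1-one
Conditions: CH2(NMe2)2 (1.5 equiv), 1,4-dioxane, rt to 40 °C
Reagents that add atoms: bis(dimethylamino)methane, CN(C)CN(C)C
Why: Phenolic Mannich reaction: the acidic phenol protonates the aminal, and the iminium ion so formed attacks C5′, the only unsubstituted ring carbon. The excess of the preformed aminal should keep the reaction at the stage of the benzylic amine.

Step 9
Reactants: 14 5,7-dihydroxy-2,2,6-trimethylchroman-4-one; 20 (R)-1-{3-[(dimethylamino)methyl]-2,6-dihydroxy-4-methoxy-5-methylphenyl}-2-methylbutan-1-one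
Product: 22 8-({2,4-dihydroxy-6-methoxy-5-methyl-3-[(2R)-2-methylbutanoyl]phenyl}methyl)-5,7-dihydroxy-2,2,6-trimethylchroman-4-one, via ortho-quinone methide 21 (not isolated)
Conditions: 20 (1.2 equiv, added in portions), 1,4-dioxane, 90 °C, Ar sweep
Reagents that add atoms: none
Why: Thermal loss of Me2NH from the zwitterionic Mannich base gives ortho-quinone methide 21, which is captured by C8 of 14 (Michael-type Friedel–Crafts alkylation) with rearomatisation of both rings. Each partner has a single free ring carbon, so direct substitution can give only the crossed diarylmethane; the stereocentre is remote from the reacting centres and no strong base is present.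

## Compound list

1 | butopyronoxyl (butyl 2,2-dimethyl-4-oxo-3,4-dihydro-2H-pyran-6-carboxylate) | CCCCOC(=O)C1=CC(=O)CC(C)(C)O1 | starting material
2 | 2,2-dimethyl-4-oxo-3,4-dihydro-2H-pyran-6-carboxylic acid | OC(=O)C1=CC(=O)CC(C)(C)O1 | intermediate
3 | (trimethylsilyl)diazomethane | C[Si](C)(C)C=[N+]=[N-] | starting material
4 | 2,2-dimethyl-4-oxo-3,4-dihydro-2H-pyran-6-carbonyl chloride | ClC(=O)C1=CC(=O)CC(C)(C)O1 | intermediate
5 | 6-(2-diazoacetyl)-2,2-dimethyl-2,3-dihydro-4H-pyran-4-one | [N-]=[N+]=CC(=O)C1=CC(=O)CC(C)(C)O1 | intermediate
6 | ethyl acetate | CCOC(C)=O | starting material
7 | lithium prop-1-yn-1-olate | CC#C[O-].[Li+] | intermediate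
8 | triisopropyl(prop-1-yn-1-yloxy)silane | CC#CO[Si](C(C)C)(C(C)C)C(C)C | intermediate
9 | 2,2-dimethyl-6-(2-oxoethenyl)-2,3-dihydro-4H-pyran-4-one (vinylketene) | O=C=CC1=CC(=O)CC(C)(C)O1 | intermediate
10 | 2,2-dimethyl-6-{3-methyl-4-oxo-2-[(triisopropylsilyl)oxy]cyclobut-2-en-1-yl}-2,3-dihydro-4H-pyran-4-one (racemic) | CC1=C(O[Si](C(C)C)(C(C)C)C(C)C)C(C1=O)C1=CC(=O)CC(C)(C)O1 | intermediate
11 | 2,2-dimethyl-6-{(1E)-3-methyl-4-oxo-2-[(triisopropylsilyl)oxy]buta-1,3-dien-1-yl}-2,3-dihydro-4H-pyran-4-one (ketenyl carbon and pyranonyl group cis on the enol ether double bond) | CC(=C=O)/C(O[Si](C(C)C)(C(C)C)C(C)C)=C\C1=CC(=O)CC(C)(C)O1 | intermediate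
12 | 2,2,6-trimethyl-7-[(triisopropylsilyl)oxy]-2,3-dihydro-4H-chromene-4,5(4aH)-dione (racemic) | CC1(C)CC(=O)C2C(=O)C(C)=C(O[Si](C(C)C)(C(C)C)C(C)C)C=C2O1 | intermediate
13 | 5-hydroxy-2,2,6-trimethyl-7-[(triisopropylsilyl)oxy]chroman-4-one | CC1(C)CC(=O)c2c(O)c(C)c(O[Si](C(C)C)(C(C)C)C(C)C)cc2O1 | intermediate
14 | 5,7-dihydroxy-2,2,6-trimethylchroman-4-one | CC1(C)CC(=O)c2c(O)c(C)c(O)cc2O1 | intermediate
15 | (R)-2-methylbutanoic acid | CC[C@@H](C)C(=O)O | starting material
16 | 2-methylbenzene-1,3,5-triol (2-methylphloroglucinol) | Cc1c(O)cc(O)cc1O | starting material
17 | (R)-2-methylbutanoyl chloride | CC[C@@H](C)C(=O)Cl | intermediate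
18 | (R)-2-methyl-1-(2,4,6-trihydroxy-3-methylphenyl)butan-1-one | CC[C@@H](C)C(=O)c1c(O)c(C)c(O)cc1O | intermediate
19 | (R)-1-(2,6-dihydroxy-4-methoxy-3-methylphenyl)-2-methylbutan-1-one | CC[C@@H](C)C(=O)c1c(O)c(C)c(OC)cc1O | intermediate
20 | (R)-1-{3-[(dimethylamino)methyl]-2,6-dihydroxy-4-methoxy-5-methylphenyl}-2-methylbutan-1-one | CC[C@@H](C)C(=O)c1c(O)c(C)c(OC)c(CN(C)C)c1O | intermediate
21 | 3-hydroxy-5-methoxy-4-methyl-6-methylidene-2-[(2R)-2-methylbutanoyl]cyclohexa-2,4-dien-1-one (ortho-quinone methide) | CC[C@@H](C)C(=O)C1=C(O)C(C)=C(OC)C(=C)C1=O | intermediate
22 | 8-({2,4-dihydroxy-6-methoxy-5-methyl-3-[(2R)-2-methylbutanoyl]phenyl}methyl)-5,7-dihydroxy-2,2,6-trimethylchroman-4-one | CC[C@@H](C)C(=O)c1c(O)c(C)c(OC)c(Cc2c(O)c(C)c(O)c3c2OC(C)(C)CC3=O)c1O | target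

## Step count and least certain steps

Total step count: 9 steps (steps 2, 3, 4, 6 and 9 run through non-isolated intermediates).

Longest linear sequence: 5 steps (steps 1, 2, 4, 5 and 9; 1 → 2 → 5 → 13 → 14 → 22). The ring A branch has 4 steps (6, 7, 8, 9) and the ynol ether branch 2 (3, 4).

**Step 4 (key step).** The vinyl unit is a β-acyl enol ether, a type that has not been carried through this benzannulation.
- Light absorption at 440 nm may be too weak for a practical rate, which would force shorter wavelengths and bring back enone–alkyne photocycloaddition at the stage of 10.
- Ketene 9 may dimerise or be captured by the phenol of 13 before it meets 8.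
- The 4π-opening of 10 may turn the pyranonyl group outward, which gives a dienylketene geometry that cannot cyclise; that isomer has to revert to 10 and reopen the other way, and during this detour the ketene can be lost to adventitious nucleophiles.
- Fallback, from 16 back to 14: 16 would be condensed with 3-methylbut-2-enoic acid (A7) in P2O5/MeSO3H at about 70 °C; the acid A7 should acylate the ring of 16 (Friedel–Crafts) to give 3-methyl-1-(2,4,6-trihydroxy-3-methylphenyl)but-2-en-1-one (F1). In the same flask F1 should close by oxa-Michael addition through either flanking hydroxyl, to 14 and to its regioisomer 5,7-dihydroxy-2,2,8-trimethylchroman-4-one (F2). The two would have to be separated; F2 could be returned to the same acid, where ring opening to F1 and re-closure (Wessely–Moser-type equilibration) would regenerate the mixture. This gives up the built-in regiocontrol but is short, uses only known chemistry and replaces steps 1 to 5.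

**Step 2.** The diazoalkane, or the diazo ketone once formed, may undergo 1,3-dipolar cycloaddition onto the C=C of the pyranone, which is flanked by two carbonyl groups despite its alkoxy donor. HCl left from the chlorination may also destroy the diazo group by protonation and loss of N2.
- Fallback, from 4 back to 5: 4 would be treated with N-isocyanoiminotriphenylphosphorane in CH2Cl2, where the isocyanide carbon should insert into the C–Cl bond (Nef-type isocyanide reaction) to give 2-(2,2-dimethyl-4-oxo-3,4-dihydro-2H-pyran-6-yl)-2-oxo-N-[(triphenylphosphoranylidene)amino]ethanimidoyl chloride (F3). Water should cleave the P=N bond of F3 to give 2-(2,2-dimethyl-4-oxo-3,4-dihydro-2H-pyran-6-yl)-2-oxoethanehydrazonoyl chloride (F4), and Et3N should remove HCl from F4 to give 5. No free diazoalkane is present at any stage.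

**Step 9.** The diarylmethane, once formed, may undergo ipso attack with retro-Friedel–Crafts exchange, which would scramble the two halves into symmetrical dimers. The quinone methide 21 may also condense with itself if capture by C8 is slow, and prolonged heating with the liberated amine may slowly epimerise the α-carbon.
- Fallback, from 14 back to 22: the roles of the rings would be exchanged and the quinone methide made at room temperature. Compound 14 would be aminomethylated at C8 with CH2(NMe2)2 to 8-[(dimethylamino)methyl]-5,7-dihydroxy-2,2,6-trimethylchroman-4-one (F5), and F5 quaternised with MeI to 1-(5,7-dihydroxy-2,2,6-trimethyl-4-oxochroman-8-yl)-N,N,N-trimethylmethanaminium iodide (F6). Stirring F6 with 19 and NaHCO3 in aqueous MeCN at rt should expel trimethylamine to give 5-hydroxy-2,2,6-trimethyl-8-methylidene-2,3-dihydro-4H-chromene-4,7(8H)-dione (F7); C5′ of 19 should then capture F7 to give 22. This route does not need 20 and avoids heat altogether.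

**Step 6.** Partial racemisation may occur through reversible loss of the α-proton from the acylium ion (ketene formation) or through enolisation of the AlCl3-bound ketone; over-acylation is a lesser risk.
- Fallback, from 15 back to 19: 17, made from 15 as in step 6, would be converted with N,O-dimethylhydroxylamine hydrochloride under Schotten–Baumann conditions (K2CO3, H2O/CH2Cl2, 0 °C) into (R)-N-methoxy-N,2-dimethylbutanamide (F8). Commercial 2,4,6-trimethoxytoluene would be lithiated between two methoxy groups with n-BuLi/TMEDA in THF to (2,4,6-trimethoxy-3-methylphenyl)lithium (F9). Addition of F9 to F8 at −78 °C and collapse of the chelated adduct on work-up with aqueous NH4Cl should give (R)-2-methyl-1-(2,4,6-trimethoxy-3-methylphenyl)butan-1-one (F10). Excess BCl3 in CH2Cl2 should then cleave the two methyl ethers of F10 that flank the carbonyl (chelation-directed) and leave the para ether, giving 19. No acylium ion is involved, and the selective methylation of step 7 is bypassed as well.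

## Further compounds

F1 | step 4 | 3-methyl-1-(2,4,6-trihydroxy-3-methylphenyl)but-2-en-1-one | CC(C)=CC(=O)c1c(O)c(C)c(O)cc1O
F2 | step 4 | 5,7-dihydroxy-2,2,8-trimethylchroman-4-one | CC1(C)CC(=O)c2c(O)cc(O)c(C)c2O1
F3 | step 2 | 2-(2,2-dimethyl-4-oxo-3,4-dihydro-2H-pyran-6-yl)-2-oxo-N-[(triphenylphosphoranylidene)amino]ethanimidoyl chloride | ClC(=NN=P(c1ccccc1)(c1ccccc1)c1ccccc1)C(=O)C1=CC(=O)CC(C)(C)O1
F4 | step 2 | 2-(2,2-dimethyl-4-oxo-3,4-dihydro-2H-pyran-6-yl)-2-oxoethanehydrazonoyl chloride | NN=C(Cl)C(=O)C1=CC(=O)CC(C)(C)O1
F5 | step 9 | 8-[(dimethylamino)methyl]-5,7-dihydroxy-2,2,6-trimethylchroman-4-one | CN(C)Cc1c(O)c(C)c(O)c2c1OC(C)(C)CC2=O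
F6 | step 9 | 1-(5,7-dihydroxy-2,2,6-trimethyl-4-oxochroman-8-yl)-N,N,N-trimethylmethanaminium iodide | C[N+](C)(C)Cc1c(O)c(C)c(O)c2c1OC(C)(C)CC2=O.[I-]
F7 | step 9 | 5-hydroxy-2,2,6-trimethyl-8-methylidene-2,3-dihydro-4H-chromene-4,7(8H)-dione | C=C1C(=O)C(C)=C(O)C2=C1OC(C)(C)CC2=O
F8 | step 6 | (R)-N-methoxy-N,2-dimethylbutanamide | CC[C@@H](C)C(=O)N(C)OC
F9 | step 6 | (2,4,6-trimethoxy-3-methylphenyl)lithium | [Li]c1c(OC)cc(OC)c(C)c1OC
F10 | step 6 | (R)-2-methyl-1-(2,4,6-trimethoxy-3-methylphenyl)butan-1-one | CC[C@@H](C)C(=O)c1c(OC)c(C)c(OC)cc1OC
A1 | alternative 1 | (R)-1-(6-hydroxy-2,4-dimethoxy-3-methylphenyl)-2-methylbutan-1-one | CC[C@@H](C)C(=O)c1c(O)cc(OC)c(C)c1OC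
A2 | alternative 1 | 3,5-dimethoxy-4-methyl-2-(trimethylsilyl)phenyl trifluoromethanesulfonate | COc1cc(OS(=O)(=O)C(F)(F)F)c([Si](C)(C)C)c(OC)c1C
A3 | alternative 2 | 5,7-dihydroxy-2,2,6-trimethylchroman-4-one | CC1(C)CC(=O)c2c(O)c(C)c(O)cc2O1
A4 | alternative 2 | 2,2-dimethyl-5-(phenylsulfinyl)-2,3-dihydro-4H-pyran-4-one | CC1(C)CC(=O)C(=CO1)S(=O)c1ccccc1
A5 | alternative 2 | 1-methoxy-2-methyl-1,3-bis[(trimethylsilyl)oxy]buta-1,3-diene | COC(O[Si](C)(C)C)=C(C)C(=C)O[Si](C)(C)C
A6 | alternative 3 | 5,7-dimethoxy-2,2,6-trimethylchroman-4-one | CC1(C)CC(=O)c2c(OC)c(C)c(OC)cc2O1
A7 | alternative 3 | 3-methylbut-2-enoic acid | CC(C)=CC(=O)O
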